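**Retrosynthetic overview**
1. No ring is built. Ring B is bought as 2,4-dibromophenol 1 and carried as its formate 2; ring A is bought as 1,2-dibromo-4-fluorobenzene 3.
2. Key disconnection, the diaryl ether C–O bond: the ring A fluoride is displaced by the ring B aryloxide, activated by an ortho formyl group. In one flask, 3 → aryllithium 4 → fluoroaldehyde 5 plus lithium aryloxide 6 → ether aldehyde 7.
3. Second disconnection, the phenolic C–O bond of ring A: formyl → hydroxyl by Baeyer–Villiger oxidation, 7 → aryl formate 8 → target 9.
4. The formyl C–C bond goes back to the C–H between F and Br of 3; formate 2 supplies both the formyl group and the aryloxide.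
5. Bond order: C–C (formyl), C–O (ether), C–O (phenol).

Assumption: the target has no stereocentre and is achiral, so no stereocontrol is needed.

**Route**

Step 1
Reactants: 1 2,4-dibromophenol
Product: 2 2,4-dibromophenyl formate
Conditions: HCO2H (4 equiv), Ac2O (3 equiv), 60 °C, 1 h; then 1, cat. NaOAc, toluene, rt, 3 h
Reagents that add atoms: acetic formic anhydride, CC(=O)OC=O (made in the flask from formic acid, OC=O, and acetic anhydride, CC(=O)OC(C)=O)
Why: O-formylation by acyl transfer: the mixed anhydride reacts at its more electrophilic, less hindered formyl carbonyl with the phenol under acetate catalysis, the usual way to electron-poor aryl formates; no stereocentre is formed.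

Step 2
Reactants: 3 1,2-dibromo-4-fluorobenzene; 2 2,4-dibromophenyl formate
Product: 7 2,3-dibromo-6-(2,4-dibromophenoxy)benzaldehyde, via aryllithium 4 (not isolated), via fluoroaldehyde 5 (not isolated), via lithium aryloxide 6 (not isolated)
Conditions: LiN(iPr)2 (1.0 equiv), THF, −78 °C, 45 min; cannulate into 2 (1.15 equiv), THF, −78 °C, 30 min; then DMSO, 70 °C, 8 h
Reagents that add atoms: none
Why: Proposed new method: a formyl-transfer/aryloxide-return relay, formally the insertion of the C(H)–C(F) unit of 3 into the acyl–oxygen bond of aryl formate 2. LiN(iPr)2 removes the most acidic proton of 3, the one flanked by F and Br (directed ortho-lithiation). Aryllithium 4 adds to the formate carbonyl (acyl substitution) and the tetrahedral adduct expels 2,4-dibromophenoxide, a good leaving group (phenol pKa about 7.8), so 5 and 6 arise in a 1:1 ratio. The new ortho formyl group, helped by the para bromine, activates the C–F bond for addition–elimination (SNAr) by 6 once DMSO frees the aryloxide from lithium; fluoride leaves far faster than the ortho bromide and LiF formation drives the step. The closest known reaction types are the formylation of aryllithiums with formate esters, the separate SNAr of 2-fluorobenzaldehydes with phenoxides, and aryne insertion into acyl–heteroatom bonds, which gives the same vicinal acyl/heteroatom pattern but could neither fix the regiochemistry nor spare the bromines. No stereocentre is formed.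

Step 3
Reactants: 7 2,3-dibromo-6-(2,4-dibromophenoxy)benzaldehyde
Product: 9 2,3-dibromo-6-(2,4-dibromophenoxy)phenol, via aryl formate 8 (not isolated)
Conditions: mCPBA (1.6 equiv), CH2Cl2, 40 °C, 16 h; then MeOH, cat. HCl, rt, 2 h
Reagents that add atoms: mCPBA, OOC(=O)c1cccc(Cl)c1
Why: Baeyer–Villiger oxidation (Dakin-type): the peracid adds to the aldehyde and the di-ortho-substituted aryl group, whose migrating carbon is made electron-rich by the ortho aryloxy group, migrates to oxygen in preference to hydride; acid-catalysed methanolysis of aryl formate 8 frees the phenol; no stereocentre is formed.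

**Compound list**
1 | 2,4-dibromophenol | Oc1ccc(Br)cc1Br | starting material
2 | 2,4-dibromophenyl formate | O=COc1ccc(Br)cc1Br | intermediate
3 | 1,2-dibromo-4-fluorobenzene | Fc1ccc(Br)c(Br)c1 | starting material
4 | (2,3-dibromo-6-fluorophenyl)lithium (not isolated) | [Li]c1c(F)ccc(Br)c1Br | intermediate
5 | 2,3-dibromo-6-fluorobenzaldehyde (not isolated) | O=Cc1c(F)ccc(Br)c1Br | intermediate
6 | lithium 2,4-dibromophenoxide (not isolated) | [Li+].[O-]c1ccc(Br)cc1Br | intermediate
7 | 2,3-dibromo-6-(2,4-dibromophenoxy)benzaldehyde | O=Cc1c(Oc2ccc(Br)cc2Br)ccc(Br)c1Br | intermediate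
8 | 2,3-dibromo-6-(2,4-dibromophenoxy)phenyl formate (not isolated) | O=COc1c(Oc2ccc(Br)cc2Br)ccc(Br)c1Br | intermediate
9 | 2,3-dibromo-6-(2,4-dibromophenoxy)phenol | Oc1c(Oc2ccc(Br)cc2Br)ccc(Br)c1Br | target

**Step count and risks**

Total step count: 3. Longest linear sequence: 3 steps (1 → 2 → 7 → 9); the ring A branch from 3 is 2 steps.

Steps most likely to fail, most risky first:

Step 2 (the proposed new relay). Possible failures are a second addition of 4 to aldehyde 5, base-induced loss of CO from formate 2 (removal of the formyl proton by 4, which returns 3), or a sluggish displacement by the lithium aryloxide. The fallback uses known chemistry and sets out from 3. LiN(iPr)2 in THF at −78 °C followed by DMF gives lithium (2,3-dibromo-6-fluorophenyl)(dimethylamino)methanolate F2, which aqueous HCl work-up hydrolyses to 5, now isolated. Heating 5 with phenol 1 and K2CO3 in DMF at 90 °C forms potassium 2,4-dibromophenoxide F3, which displaces the fluoride in a classical SNAr. The fallback comes back to the route at 7.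

Step 3. Possible failures are hydride migration to the benzoic acid in place of aryl migration, or slow oxidation of the hindered, halogen-rich aldehyde. The fallback sets out from 7 and removes the competing hydride. MeMgBr in THF at −78 to 0 °C gives rac-1-[2,3-dibromo-6-(2,4-dibromophenoxy)phenyl]ethanol F4. Dess–Martin periodinane in CH2Cl2 oxidises it to 1-[2,3-dibromo-6-(2,4-dibromophenoxy)phenyl]ethanone F5, which removes the stereocentre again. Baeyer–Villiger oxidation with mCPBA and CF3CO2H in CH2Cl2, where aryl migrates in preference to methyl, gives 2,3-dibromo-6-(2,4-dibromophenoxy)phenyl acetate F6. K2CO3 in MeOH cleaves the acetate, and the fallback comes back to the route at 9.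

Step 1. Possible failures are incomplete formylation of the electron-poor phenol, or hydrolysis or loss of CO from 2 during isolation. The fallback sets out from 1 and replaces acyl transfer from an anhydride by O-imidoylation. (Chloromethylidene)dimethyliminium chloride, made from DMF and oxalyl chloride, reacts with 1 in CH2Cl2 at 0 °C to give N-[(2,4-dibromophenoxy)methylidene]-N-methylmethanaminium chloride F1. Cold aqueous NaOAc hydrolyses F1 at the C=N bond, and the fallback comes back to the route at 2.

**Further compounds**
F1 | step 1 | N-[(2,4-dibromophenoxy)methylidene]-N-methylmethanaminium chloride | C[N+](C)=COc1ccc(Br)cc1Br.[Cl-]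
F2 | step 2 | lithium (2,3-dibromo-6-fluorophenyl)(dimethylamino)methanolate (racemic) | [Li+].[O-]C(N(C)C)c1c(F)ccc(Br)c1Br
F3 | step 2 | potassium 2,4-dibromophenoxide | [K+].[O-]c1ccc(Br)cc1Br
F4 | step 3 | rac-1-[2,3-dibromo-6-(2,4-dibromophenoxy)phenyl]ethanol | CC(O)c1c(Oc2ccc(Br)cc2Br)ccc(Br)c1Br
F5 | step 3 | 1-[2,3-dibromo-6-(2,4-dibromophenoxy)phenyl]ethanone | CC(=O)c1c(Oc2ccc(Br)cc2Br)ccc(Br)c1Br
F6 | step 3 | 2,3-dibromo-6-(2,4-dibromophenoxy)phenyl acetate | CC(=O)Oc1c(Oc2ccc(Br)cc2Br)ccc(Br)c1Br
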